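The cyclohex-2-en-1-one ring (C1 ketone, C2 acetoxy, C3 methyl, C4 hydroxyl, C5 methylene, C6 alkylidene) is disconnected at C5–C6 and C3–C4. The key step exploits the enolised C1/C2 dione flanked by C3 and C6 as a latent 2,3-dioxygenated 1,3-diene and C4–C5 as a two-carbon dienophile: a catalytic enantioselective Diels–Alder reaction of a 2,3-bis(silyloxy)penta-1,3-diene with but-3-en-2-one forms both bonds and sets C4, whose acetyl group later becomes the hydroxyl by Baeyer–Villiger oxidation. Saegusa–Ito oxidation restores the C2=C3 enol double bond, and the angeloylated side-chain ketone is joined at C6 by aldol condensation.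

Key step: step 5

Remark: the facial sense of the oxazaborolidinium catalyst (step 5) and of D-proline (step 1) is assigned by analogy with the accepted transition-state models; the antipodal catalyst would be used if the sense were opposite.

Step 1
Reactants: 1 6-methylhept-5-en-2-one; 2 nitrosobenzene
Product: 3 (3S)-6-methyl-3-[(phenylamino)oxy]hept-5-en-2-one
Conditions: D-proline (20 mol %), DMSO, rt, slow addition of 2 to excess 1
Reagents that add atoms: none
Why: Proline-catalysed α-aminoxylation (nitroso aldol reaction): the more substituted enamine of the methyl ketone attacks the oxygen of nitrosobenzene at the methylene carbon, and D-proline should set the 3S centre by the same hydrogen-bonded transition state that gives the R products with L-proline.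

Step 2
Reactants: 3 (3S)-6-methyl-3-[(phenylamino)oxy]hept-5-en-2-one
Product: 4 (3S)-3-hydroxy-6-methylhept-5-en-2-one
Conditions: CuSO4·5H2O (30 mol %), MeOH, 0 °C
Reagents that add atoms: none
Why: Copper-catalysed N–O bond cleavage of the aminooxy ketone in methanol releases the α-hydroxy ketone under near-neutral conditions at 0 °C, so the enolisable α-stereocentre and the trisubstituted alkene should be left unchanged.

Step 3
Reactants: 4 (3S)-3-hydroxy-6-methylhept-5-en-2-one; 5 angelic acid [(2Z)-2-methylbut-2-enoic acid]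
Product: 7 (3S)-6-methyl-2-oxohept-5-en-3-yl (2Z)-2-methylbut-2-enoate, via angeloyl 2,4,6-trichlorobenzoyl anhydride 6 (not isolated)
Conditions: 5, 2,4,6-trichlorobenzoyl chloride, Et3N, toluene, rt; then 4, toluene, 60 °C
Reagents that add atoms: 2,4,6-trichlorobenzoyl chloride, O=C(Cl)c1c(Cl)cc(Cl)cc1Cl (atoms only in intermediate 6)
Why: Yamaguchi esterification: the alcohol attacks the less hindered angeloyl carbonyl of the mixed anhydride without a nucleophilic catalyst, which should avoid Z to E isomerisation to the tiglate and does not involve the stereocentre.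

Step 4
Reactants: 8 pentane-2,3-dione
Product: 10 (3Z)-2-[(triethylsilyl)oxy]-3-[(triisopropylsilyl)oxy]penta-1,3-diene, via (3Z)-3-[(triisopropylsilyl)oxy]pent-3-en-2-one 9 (not isolated)
Conditions: iPr3SiOTf (1.0 equiv), Et3N, CH2Cl2, 0 °C; then Et3SiOTf (1.1 equiv), Et3N, 0 °C to rt
Reagents that add atoms: triisopropylsilyl triflate, CC(C)[Si](OS(=O)(=O)C(F)(F)F)(C(C)C)C(C)C; triethylsilyl triflate, CC[Si](CC)(CC)OS(=O)(=O)C(F)(F)F
Why: Two soft enolisations with silyl triflate and amine base: the first silylates the conjugated, more substituted enol of the dione (methyl cis to the silyloxy group, equilibrated by the triflate), the second turns the remaining methyl ketone into its triethylsilyl enol ether, which gives a 2,3-bis(silyloxy)diene whose two oxygens carry silyl groups of different lability.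

Step 5
Reactants: 10 (3Z)-2-[(triethylsilyl)oxy]-3-[(triisopropylsilyl)oxy]penta-1,3-diene; 11 but-3-en-2-one
Product: 12 1-[(1R,2R)-2-methyl-4-[(triethylsilyl)oxy]-3-[(triisopropylsilyl)oxy]cyclohex-3-en-1-yl]ethan-1-one
Conditions: (S)-1-(2-methylphenyl)-3,3-diphenyltetrahydro-1H,3H-pyrrolo[1,2-c][1,3,2]oxazaborole (10 mol %), HNTf2 (8 mol %), CH2Cl2, −78 °C
Reagents that add atoms: none
Why: The enone bound to the cationic boron reacts as a LUMO-lowered dienophile with the electron-rich diene in a concerted, asynchronous normal-demand [4+2] cycloaddition; the closest known reaction type is the chiral oxazaborolidinium-catalysed Diels–Alder reaction of 2-silyloxy-1,3-dienes with acrylates and enones. The cyclohexene ring is closed by intermolecular [4+2] cycloaddition, suprafacial on both components, the CH2 terminus of the diene bonding to the β-carbon of the enone and the methyl-bearing terminus to its α-carbon. The acetyl-bearing centre (R) is set by the catalyst, which shields one face of the coordinated enone; the neighbouring methyl-bearing centre follows from the endo transition state and the geometry of the propenyl terminus (cis) and is erased in step 6. The step needs "ortho" regioselectivity, secured by the terminal methyl group that places the larger HOMO coefficient on the CH2 terminus, and facial selectivity, secured by the catalyst. The triethylsilyl and triisopropylsilyl enol ethers are chosen to survive the Lewis acid at −78 °C.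

Step 6
Reactants: 12 1-[(1R,2R)-2-methyl-4-[(triethylsilyl)oxy]-3-[(triisopropylsilyl)oxy]cyclohex-3-en-1-yl]ethan-1-one
Product: 13 (4R)-4-acetyl-3-methyl-2-[(triisopropylsilyl)oxy]cyclohex-2-en-1-one
Conditions: Pd(OAc)2 (1.05 equiv), MeCN, rt
Reagents that add atoms: none
Why: Saegusa–Ito oxidation: divalent palladium attacks only the labile triethylsilyl enol ether, the palladium enolate carries the metal on the triisopropylsilyloxy-bearing carbon and β-hydride elimination of the single adjacent hydrogen forms the 2-silyloxy enone, which removes the auxiliary methyl stereocentre while the acetyl-bearing centre is not enolised in the neutral medium.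

Step 7
Reactants: 13 (4R)-4-acetyl-3-methyl-2-[(triisopropylsilyl)oxy]cyclohex-2-en-1-one
Product: 14 (1R)-2-methyl-4-oxo-3-[(triisopropylsilyl)oxy]cyclohex-2-en-1-yl acetate
Conditions: mCPBA, NaHCO3, CH2Cl2, 0 °C to rt
Reagents that add atoms: mCPBA, OOC(=O)c1cccc(Cl)c1
Why: Baeyer–Villiger oxidation of the saturated methyl ketone with migration of the secondary allylic ring carbon and retention of configuration; the cross-conjugated ring ketone and the hindered, carbonyl-conjugated enol ether double bond should react more slowly with the buffered peracid.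

Step 8
Reactants: 14 (1R)-2-methyl-4-oxo-3-[(triisopropylsilyl)oxy]cyclohex-2-en-1-yl acetate
Product: 15 (4R)-4-hydroxy-3-methyl-2-[(triisopropylsilyl)oxy]cyclohex-2-en-1-one
Conditions: K2CO3 (0.2 equiv), MeOH, 0 °C
Reagents that add atoms: none
Why: Zemplén-type transesterification with catalytic carbonate in methanol cleaves the secondary acetate, while the bulky triisopropylsilyl enol ether should survive at 0 °C and the stereocentre is not involved.

Step 9
Reactants: 15 (4R)-4-hydroxy-3-methyl-2-[(triisopropylsilyl)oxy]cyclohex-2-en-1-one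
Product: 16 (4R)-4-[(tert-butyldimethylsilyl)oxy]-3-methyl-2-[(triisopropylsilyl)oxy]cyclohex-2-en-1-one
Conditions: tBuMe2SiCl, imidazole, DMF, rt
Reagents that add atoms: tert-butyldimethylsilyl chloride, CC(C)(C)[Si](C)(C)Cl
Why: Silyl ether formation at the secondary allylic alcohol under standard imidazole catalysis gives a protecting group that withstands the enolate chemistry and is cleaved by fluoride far more slowly than the enol silyl ether.

Step 10
Reactants: 16 (4R)-4-[(tert-butyldimethylsilyl)oxy]-3-methyl-2-[(triisopropylsilyl)oxy]cyclohex-2-en-1-one; 7 (3S)-6-methyl-2-oxohept-5-en-3-yl (2Z)-2-methylbut-2-enoate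
Product: 18 (3S)-2-[(5R)-5-[(tert-butyldimethylsilyl)oxy]-4-methyl-2-oxo-3-[(triisopropylsilyl)oxy]cyclohex-3-en-1-yl]-2-hydroxy-6-methylhept-5-en-3-yl (2Z)-2-methylbut-2-enoate (mixture at the two new centres), via lithium dienolate 17 (not isolated)
Conditions: LiN(iPr)2, THF, −78 °C; then 7, −78 °C; AcOH quench at −78 °C
Reagents that add atoms: lithium diisopropylamide, [Li+].CC(C)[N-]C(C)C (lithium only in intermediate 17)
Why: Directed aldol addition: kinetic deprotonation at the only α-methylene gives the cross-conjugated lithium enolate, which adds to the chelating α-acyloxy methyl ketone; the two new stereocentres form as a mixture and are both removed in step 11, and the cold acidic quench should prevent retro-aldol cleavage and acyl migration.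

Step 11
Reactants: 18 aldol adduct
Product: 20 (2E,3S)-2-[(5R)-5-[(tert-butyldimethylsilyl)oxy]-4-methyl-2-oxo-3-[(triisopropylsilyl)oxy]cyclohex-3-en-1-ylidene]-6-methylhept-5-en-3-yl (2Z)-2-methylbut-2-enoate, via tertiary methanesulfonate 19 (not isolated)
Conditions: MsCl, Et3N, CH2Cl2, 0 °C to rt
Reagents that add atoms: methanesulfonyl chloride, CS(=O)(=O)Cl (atoms only in intermediate 19)
Why: Dehydration by mesylation of the tertiary alcohol (through sulfene) and E1cB elimination via the ring enolate gives the conjugated tetrasubstituted alkene, and the E isomer should prevail because the larger acyloxy-bearing group avoids the position syn to the carbonyl oxygen in the elimination and in the product.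

Step 12
Reactants: 20 silylated enone
Product: 22 (2E,3S)-2-[(5R)-3-acetoxy-5-[(tert-butyldimethylsilyl)oxy]-4-methyl-2-oxocyclohex-3-en-1-ylidene]-6-methylhept-5-en-3-yl (2Z)-2-methylbut-2-enoate, via tetrabutylammonium diosphenolate 21 (not isolated)
Conditions: Ac2O (3 equiv), Bu4NF (1.05 equiv), THF, −78 °C; pH 7 buffer
Reagents that add atoms: acetic anhydride, CC(=O)OC(C)=O; tetrabutylammonium fluoride, [F-].CCCC[N+](CCCC)(CCCC)CCCC (cation only in intermediate 21)
Why: Fluoride-induced cleavage of the enol silyl ether, which is much faster than that of the secondary alkyl silyl ether, followed by O-acetylation of the ammonium diosphenolate by acetic anhydride already present, should give the enol acetate before the enolate can expel the β-silyloxy group.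

Step 13
Reactants: 22 enol acetate silyl ether
Product: 23 (2E,3S)-2-[(5R)-3-acetoxy-5-hydroxy-4-methyl-2-oxocyclohex-3-en-1-ylidene]-6-methylhept-5-en-3-yl (2Z)-2-methylbut-2-enoate (CNP0389456.1)
Conditions: HF·pyridine, pyridine, THF, 0 °C to rt
Reagents that add atoms: none
Why: Fluoride desilylation of the secondary silyl ether with buffered hydrogen fluoride–pyridine leaves the enol acetate and the angelate intact and avoids the basic conditions under which the acetyl group could migrate to the freed hydroxyl.

Compound list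
1 | 6-methylhept-5-en-2-one | CC(=O)CCC=C(C)C | starting material
2 | nitrosobenzene | O=Nc1ccccc1 | starting material
3 | (3S)-6-methyl-3-[(phenylamino)oxy]hept-5-en-2-one | CC(=O)[C@@H](ONc1ccccc1)CC=C(C)C | intermediate
4 | (3S)-3-hydroxy-6-methylhept-5-en-2-one | CC(=O)[C@@H](O)CC=C(C)C | intermediate
5 | angelic acid, (2Z)-2-methylbut-2-enoic acid | C/C=C(/C)C(=O)O | starting material
6 | (2Z)-2-methylbut-2-enoic 2,4,6-trichlorobenzoic anhydride | C/C=C(/C)C(=O)OC(=O)c1c(Cl)cc(Cl)cc1Cl | intermediate (not isolated)
7 | (3S)-6-methyl-2-oxohept-5-en-3-yl (2Z)-2-methylbut-2-enoate | C/C=C(/C)C(=O)O[C@@H](CC=C(C)C)C(C)=O | intermediate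
8 | pentane-2,3-dione | CCC(=O)C(C)=O | starting material
9 | (3Z)-3-[(triisopropylsilyl)oxy]pent-3-en-2-one | CC(=O)/C(O[Si](C(C)C)(C(C)C)C(C)C)=C/C | intermediate (not isolated)
10 | (3Z)-2-[(triethylsilyl)oxy]-3-[(triisopropylsilyl)oxy]penta-1,3-diene | C=C(O[Si](CC)(CC)CC)/C(O[Si](C(C)C)(C(C)C)C(C)C)=C/C | intermediate
11 | but-3-en-2-one | C=CC(C)=O | starting material
12 | 1-[(1R,2R)-2-methyl-4-[(triethylsilyl)oxy]-3-[(triisopropylsilyl)oxy]cyclohex-3-en-1-yl]ethan-1-one (cis) | CC(=O)[C@@H]1CCC(O[Si](CC)(CC)CC)=C(O[Si](C(C)C)(C(C)C)C(C)C)[C@@H]1C | intermediate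
13 | (4R)-4-acetyl-3-methyl-2-[(triisopropylsilyl)oxy]cyclohex-2-en-1-one | CC(=O)[C@@H]1CCC(=O)C(O[Si](C(C)C)(C(C)C)C(C)C)=C1C | intermediate
14 | (1R)-2-methyl-4-oxo-3-[(triisopropylsilyl)oxy]cyclohex-2-en-1-yl acetate | CC(=O)O[C@@H]1CCC(=O)C(O[Si](C(C)C)(C(C)C)C(C)C)=C1C | intermediate
15 | (4R)-4-hydroxy-3-methyl-2-[(triisopropylsilyl)oxy]cyclohex-2-en-1-one | O[C@@H]1CCC(=O)C(O[Si](C(C)C)(C(C)C)C(C)C)=C1C | intermediate
16 | (4R)-4-[(tert-butyldimethylsilyl)oxy]-3-methyl-2-[(triisopropylsilyl)oxy]cyclohex-2-en-1-one | CC(C)(C)[Si](C)(C)O[C@@H]1CCC(=O)C(O[Si](C(C)C)(C(C)C)C(C)C)=C1C | intermediate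
17 | lithium (5R)-5-[(tert-butyldimethylsilyl)oxy]-4-methyl-3-[(triisopropylsilyl)oxy]cyclohexa-1,3-dien-2-olate | [Li+].[O-]C1=CC[C@@H](O[Si](C)(C)C(C)(C)C)C(C)=C1O[Si](C(C)C)(C(C)C)C(C)C | intermediate (not isolated)
18 | (3S)-2-[(5R)-5-[(tert-butyldimethylsilyl)oxy]-4-methyl-2-oxo-3-[(triisopropylsilyl)oxy]cyclohex-3-en-1-yl]-2-hydroxy-6-methylhept-5-en-3-yl (2Z)-2-methylbut-2-enoate (epimers at the carbinol carbon and at ring C1) | C/C=C(/C)C(=O)O[C@@H](CC=C(C)C)C(C)(O)C1C[C@@H](O[Si](C)(C)C(C)(C)C)C(C)=C(O[Si](C(C)C)(C(C)C)C(C)C)C1=O | intermediate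
19 | methanesulfonate of the tertiary alcohol of 18 | C/C=C(/C)C(=O)O[C@@H](CC=C(C)C)C(C)(OS(C)(=O)=O)C1C[C@@H](O[Si](C)(C)C(C)(C)C)C(C)=C(O[Si](C(C)C)(C(C)C)C(C)C)C1=O | intermediate (not isolated)
20 | (2E,3S)-2-[(5R)-5-[(tert-butyldimethylsilyl)oxy]-4-methyl-2-oxo-3-[(triisopropylsilyl)oxy]cyclohex-3-en-1-ylidene]-6-methylhept-5-en-3-yl (2Z)-2-methylbut-2-enoate | C/C=C(/C)C(=O)O[C@@H](CC=C(C)C)/C(C)=C1\C[C@@H](O[Si](C)(C)C(C)(C)C)C(C)=C(O[Si](C(C)C)(C(C)C)C(C)C)C1=O | intermediate
21 | tetrabutylammonium enolate (2-oxido enone) formed from 20 by loss of the triisopropylsilyl group | C/C=C(/C)C(=O)O[C@@H](CC=C(C)C)/C(C)=C1\C[C@@H](O[Si](C)(C)C(C)(C)C)C(C)=C([O-])C1=O.CCCC[N+](CCCC)(CCCC)CCCC | intermediate (not isolated)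
22 | (2E,3S)-2-[(5R)-3-acetoxy-5-[(tert-butyldimethylsilyl)oxy]-4-methyl-2-oxocyclohex-3-en-1-ylidene]-6-methylhept-5-en-3-yl (2Z)-2-methylbut-2-enoate | C/C=C(/C)C(=O)O[C@@H](CC=C(C)C)/C(C)=C1\C[C@@H](O[Si](C)(C)C(C)(C)C)C(C)=C(OC(C)=O)C1=O | intermediate
23 | (2E,3S)-2-[(5R)-3-acetoxy-5-hydroxy-4-methyl-2-oxocyclohex-3-en-1-ylidene]-6-methylhept-5-en-3-yl (2Z)-2-methylbut-2-enoate, CNP0389456.1 | C/C=C(/C)C(=O)O[C@@H](CC=C(C)C)/C(C)=C1\C[C@@H](O)C(C)=C(OC(C)=O)C1=O | target

Total step count: 13. Longest linear sequence: 10 steps (steps 4 to 13, from pentane-2,3-dione 8); the side-chain ketone 7 (steps 1 to 3) enters at step 10.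

Steps most likely to fail

Step 5 (key step). What may go wrong is protodesilylation of the acid-sensitive diene, a stepwise Mukaiyama–Michael addition that stops at the open-chain stage, or insufficient facial discrimination by the catalyst. The fallback sets out from 10 and 11 and gives up the chiral catalyst. An uncatalysed thermal Diels–Alder reaction (toluene, 80 °C) should give racemic cis-1-[2-methyl-4-[(triethylsilyl)oxy]-3-[(triisopropylsilyl)oxy]cyclohex-3-en-1-yl]ethan-1-one F1. Saegusa–Ito oxidation as in step 6 should then give racemic 4-acetyl-3-methyl-2-[(triisopropylsilyl)oxy]cyclohex-2-en-1-one F2, and Baeyer–Villiger oxidation as in step 7 racemic 2-methyl-4-oxo-3-[(triisopropylsilyl)oxy]cyclohex-2-en-1-yl acetate F3. Enzymatic kinetic resolution of F3 by alcoholysis (Candida antarctica lipase B, butan-1-ol, tert-butyl methyl ether) should cleave the R acetate preferentially, following the empirical size rule for lipases with the methyl-substituted alkene carbon as the larger substituent. The route is rejoined at alcohol 15; the S acetate stays unreacted and is separated.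

Step 10. What may go wrong is proton transfer from the enolisable ketone 7 to the lithium enolate instead of addition, or retro-aldol cleavage of the hindered adduct. The fallback sets out from 16 and replaces the lithium enolate by a neutral nucleophile. Soft enolisation (tBuMe2SiOTf, Et3N, CH2Cl2, 0 °C) should give (5R)-2,5-bis[(tert-butyldimethylsilyl)oxy]-4-methyl-3-[(triisopropylsilyl)oxy]cyclohexa-1,3-diene F4. A Mukaiyama aldol addition of F4 to 7 (BF3·OEt2, CH2Cl2, −78 °C, kept cold to avoid ionisation of the allylic silyl ether) returns to the route at 18.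

Step 11. What may go wrong is elimination under kinetic control that gives the wrong double-bond geometry. The fallback sets out from 18 and corrects the geometry after the fact. The same elimination is run, and the (2Z)-isomer of 20, (2Z,3S)-2-[(5R)-5-[(tert-butyldimethylsilyl)oxy]-4-methyl-2-oxo-3-[(triisopropylsilyl)oxy]cyclohex-3-en-1-ylidene]-6-methylhept-5-en-3-yl (2Z)-2-methylbut-2-enoate F5, is separated. F5 is then equilibrated with catalytic iodine in CH2Cl2 under visible light (reversible iodine-atom addition) towards the less strained E isomer, which rejoins the route at 20.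

Further compounds
F1 | step 5 | racemic cis-1-[2-methyl-4-[(triethylsilyl)oxy]-3-[(triisopropylsilyl)oxy]cyclohex-3-en-1-yl]ethan-1-one | CC(=O)C1CCC(O[Si](CC)(CC)CC)=C(O[Si](C(C)C)(C(C)C)C(C)C)C1C
F2 | step 5 | racemic 4-acetyl-3-methyl-2-[(triisopropylsilyl)oxy]cyclohex-2-en-1-one | CC(=O)C1CCC(=O)C(O[Si](C(C)C)(C(C)C)C(C)C)=C1C
F3 | step 5 | racemic 2-methyl-4-oxo-3-[(triisopropylsilyl)oxy]cyclohex-2-en-1-yl acetate | CC(=O)OC1CCC(=O)C(O[Si](C(C)C)(C(C)C)C(C)C)=C1C
F4 | step 10 | (5R)-2,5-bis[(tert-butyldimethylsilyl)oxy]-4-methyl-3-[(triisopropylsilyl)oxy]cyclohexa-1,3-diene | CC(C)(C)[Si](C)(C)O[C@@H]1CC=C(O[Si](C)(C)C(C)(C)C)C(O[Si](C(C)C)(C(C)C)C(C)C)=C1C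
F5 | step 11 | (2Z,3S)-2-[(5R)-5-[(tert-butyldimethylsilyl)oxy]-4-methyl-2-oxo-3-[(triisopropylsilyl)oxy]cyclohex-3-en-1-ylidene]-6-methylhept-5-en-3-yl (2Z)-2-methylbut-2-enoate | C/C=C(/C)C(=O)O[C@@H](CC=C(C)C)/C(C)=C1/C[C@@H](O[Si](C)(C)C(C)(C)C)C(C)=C(O[Si](C(C)C)(C(C)C)C(C)C)C1=O
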